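**Plan**
- Retrosynthetic cuts, in order: ring bond C1–C2 of the cyclopentenone (aldol), which opens the ring to methyl (Z)-3,6-dioxodocos-4-enoate; the Z-ene-1,4-dione back to a 2,5-disubstituted furan; the CH2–CH2 bond between C4' and C5' of the hexadecyl chain (counted from the ring); the furan C5–CH2CO2Me bond; a Wittig C=C.
- Enabling feature: ring atoms C2(OH)–C3=C4–C5(=O) are the four carbons of a furan at the enedione oxidation level, and C1 with its CO2Me is the furan's CH2CO2Me arm. The chain bond lies between two unbranched methylenes four carbons from that ring, so both partners can be written as acids R–CH2–CO2H.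
- Forward: furfural is taken to 5-(furan-2-yl)pentanoic acid (Wittig, H2), and radical alkylation adds the acetate arm. One electrolysis then dearomatises the furan to its 2,5-dimethoxy-2,5-dihydrofuran and joins the chain by mixed Kolbe pairing with tridecanoic acid.
- Mild hydrolysis gives the Z-enedione, and a 5-(enolexo)-exo-trig aldol, the presumed biosynthetic closure, forms the only ring last.
- Stereochemistry: the C2 carbinol centre (R) is set in the last step by a bifunctional cinchona squaramide catalyst. C1 (R) is an epimerisable β-keto ester centre and settles with CO2Me trans to hexadecyl and cis to OH.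

Key step: step 4

Remark: the neutral Z-enedione β-keto ester 11 is assumed to close only slowly without base at low temperature, so that it reaches the chiral catalyst before uncatalysed closure.

**Step 1**
Reactants: 1 furfural (furan-2-carbaldehyde); 2 (3-carboxypropyl)triphenylphosphonium bromide
Product: 4 5-(furan-2-yl)pent-4-enoic acid (E/Z mixture), via phosphonium ylide carboxylate 3 (not isolated)
Conditions: 2 (1.2 equiv), NaHMDS (2.4 equiv), THF, 0 °C; then 1, 0 °C to rt; aq. HCl work-up
Reagents that add atoms: none
Why: Wittig olefination of a non-enolisable heteroaryl aldehyde with the carboxylate-bearing non-stabilised ylide is standard, and the alkene geometry does not matter because the double bond is saturated in step 2.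

**Step 2**
Reactants: 4 5-(furan-2-yl)pent-4-enoic acid
Product: 5 5-(furan-2-yl)pentanoic acid
Conditions: H2 (1 atm), 5% Pd/C, EtOAc, rt, stopped after uptake of 1 equiv H2
Reagents that add atoms: none
Why: Heterogeneous catalytic hydrogenation should reduce the conjugated exocyclic C=C much faster than the aromatic furan ring, so the vinylfuran gives the alkylfuran.

**Step 3**
Reactants: 5 5-(furan-2-yl)pentanoic acid; 6 methyl iodoacetate
Product: 7 5-[5-(2-methoxy-2-oxoethyl)furan-2-yl]pentanoic acid
Conditions: 6 (1.5 equiv), FeSO4·7H2O (0.3 equiv), 30% aq. H2O2 (slow addition), DMSO, rt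
Reagents that add atoms: none
Why: Homolytic aromatic substitution under Fenton-type conditions (methyl radicals from DMSO abstract iodine from 6, the electrophilic •CH2CO2Me radical adds to the free α-position C5 of the electron-rich 2-alkylfuran, Fe(III) oxidation and proton loss restore the furan) is an established way to furan-2-acetates and tolerates the free acid.

**Step 4**
Reactants: 7 5-[5-(2-methoxy-2-oxoethyl)furan-2-yl]pentanoic acid; 8 tridecanoic acid
Product: 10 methyl 2-(5-hexadecyl-2,5-dimethoxy-2,5-dihydrofuran-2-yl)acetate (cis/trans mixture), via dimethoxydihydrofuran acid 9 (not isolated)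
Conditions: 8 (4 equiv), NaOMe (0.1 equiv per CO2H), MeOH under a hexane layer, undivided cell, smooth Pt anode, Pt cathode, constant current; ca. 2.2 F per mol of 7 at 0 °C and low current density, then ≥0.25 A cm⁻² at 40 °C until the acids are consumed
Reagents that add atoms: methanol, CO
Why: Proposed new method: at the anode the 2,5-dialkylfuran ring of 7, the most easily oxidised site, should first give up two electrons and add methanol at C2 and C5 (Clauson-Kaas 1,4-dimethoxylation) to give ketal acid 9, and at high current density the carboxylates of 9 and 8 should then each lose one electron and CO2 and pair as primary alkyl radicals at the electrode surface, making the CH2–CH2 bond between C4' and C5' of the future hexadecyl chain (mixed Kolbe coupling). The closest known reaction types are the mixed Kolbe electrolysis of two fatty acids and the anodic methoxylation of 2,5-dialkylfurans in methanol, which share solvent, anode and electrolyte; their union in one electrolysis of a furan-bearing acid is the unproven part. No ring is closed: the furan ring is kept and only dearomatised to the 2,5-dihydrofuran bis-ketal, a masked Z-ene-1,4-dione. The two ketal stereocentres (C2 and C5 of the dihydrofuran) form without control, which is harmless because both diastereomers hydrolyse to the same enedione. The step needs cross- rather than homo-coupling, secured by the fourfold excess of cheap 8 (its dimer tetracosane is non-polar and leaves in the hexane layer), and radical pairing rather than two-electron Hofer–Moest oxidation, secured by both radicals being primary and unstabilised together with smooth platinum, high current density and the weakly acidic medium. It also needs the ring to survive the second stage, which rests on the low oxidation potential of the furan (it is converted before any carboxylate is discharged), on the bis-ketal alkene no longer being oxidisable, and on the four-carbon tether offering the primary radical only a slow 6-exo attack on that alkene.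

**Step 5**
Reactants: 10 methyl 2-(5-hexadecyl-2,5-dimethoxy-2,5-dihydrofuran-2-yl)acetate
Product: 11 methyl (Z)-3,6-dioxodocos-4-enoate
Conditions: SiO2 wetted with 10% aq. oxalic acid, CH2Cl2, 0 °C, dark; filtration, evaporation below 0 °C, used at once
Reagents that add atoms: water, O
Why: Mild acid hydrolysis of a 2,5-dialkyl-2,5-dimethoxy-2,5-dihydrofuran, whose two tertiary ketal carbons ionise readily, is the classical unmasking of a cis-ene-1,4-dione; the Z geometry is inherited from the ring and should be kept by working cold, briefly and in the dark.

**Step 6**
Reactants: 11 methyl (Z)-3,6-dioxodocos-4-enoate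
Product: 12 methyl (1R,2R)-2-hexadecyl-2-hydroxy-5-oxocyclopent-3-ene-1-carboxylate
Conditions: quinidine- or quinine-derived 3,5-bis(trifluoromethyl)phenyl squaramide (10 mol%, the pseudo-enantiomer that gives the (2R) carbinol), toluene–CH2Cl2 (4:1), −40 °C; cold filtration through a short silica pad
Reagents that add atoms: none
Why: Proposed new method: the quinuclidine nitrogen of the catalyst should deprotonate the acidic C2 methylene of the β-keto ester while the squaramide N–H pair hydrogen-bonds the C6 ketone, so that the 5-(enolexo)-exo-trig aldol of C2 onto C6 (possible only from the Z-enedione) runs inside a chiral ion pair that selects one face of the ketone and sets the carbinol centre, after which the epimerisable β-keto ester centre C1 settles with CO2Me trans to the hexadecyl chain and cis (hydrogen-bonded) to OH; the closest known reaction types are the base-mediated racemic closure of Z-3,6-dioxo-4-enoates to 4-hydroxycyclopentenones and the cinchona squaramide- or thiourea-catalysed enantioselective additions of 1,3-dicarbonyl pronucleophiles to ketones, and the sense of induction is to be established on the first run.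

**Compound list**
1 | furfural (furan-2-carbaldehyde) | O=Cc1ccco1 | starting material
2 | (3-carboxypropyl)triphenylphosphonium bromide | OC(=O)CCC[P+](c1ccccc1)(c1ccccc1)c1ccccc1.[Br-] | starting material
3 | sodium 4-(triphenyl-λ5-phosphanylidene)butanoate (ylide carboxylate, not isolated) | [Na+].[O-]C(=O)CCC=P(c1ccccc1)(c1ccccc1)c1ccccc1 | intermediate
4 | 5-(furan-2-yl)pent-4-enoic acid (E/Z mixture) | OC(=O)CCC=Cc1ccco1 | intermediate
5 | 5-(furan-2-yl)pentanoic acid | OC(=O)CCCCc1ccco1 | intermediate
6 | methyl iodoacetate | COC(=O)CI | starting material
7 | 5-[5-(2-methoxy-2-oxoethyl)furan-2-yl]pentanoic acid | COC(=O)Cc1ccc(CCCCC(=O)O)o1 | intermediate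
8 | tridecanoic acid | CCCCCCCCCCCCC(=O)O | starting material
9 | 5-[2,5-dimethoxy-5-(2-methoxy-2-oxoethyl)-2,5-dihydrofuran-2-yl]pentanoic acid (cis/trans mixture, not isolated) | COC(=O)CC1(OC)C=CC(CCCCC(=O)O)(OC)O1 | intermediate
10 | methyl 2-(5-hexadecyl-2,5-dimethoxy-2,5-dihydrofuran-2-yl)acetate (cis/trans mixture) | CCCCCCCCCCCCCCCCC1(OC)C=CC(CC(=O)OC)(OC)O1 | intermediate
11 | methyl (Z)-3,6-dioxodocos-4-enoate | CCCCCCCCCCCCCCCCC(=O)/C=C\C(=O)CC(=O)OC | intermediate
12 | methyl (1R,2R)-2-hexadecyl-2-hydroxy-5-oxocyclopent-3-ene-1-carboxylate | CCCCCCCCCCCCCCCC[C@@]1(O)C=CC(=O)[C@@H]1C(=O)OC | target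

**Count**
Total steps: 6. Longest linear sequence: 6 steps (1 → 4 → 5 → 7 → 10 → 11 → 12); acid 8 enters at step 4.

**Steps most likely to fail**

Step 4. The furan radical cation may lose a proton from the activated CH2CO2Me arm, giving side-chain instead of nuclear methoxylation. Two-electron oxidation of the radicals may outrun their pairing, and statistical homo-coupling drains the valuable acid. The fallback separates the two events with known chemistry; it sets out from 7 and comes back at 11. Acid 7 is esterified with N-hydroxyphthalimide (DIC, cat. DMAP, CH2Cl2) to the redox-active ester 1,3-dioxoisoindolin-2-yl 5-[5-(2-methoxy-2-oxoethyl)furan-2-yl]pentanoate F1. Nickel-catalysed decarboxylative alkyl–alkyl Negishi coupling of F1 with didodecylzinc prepared beforehand (NiCl2·glyme, 4,4'-di-tert-butyl-2,2'-bipyridine, THF/DMF, rt) should form the same CH2–CH2 bond and give methyl 2-(5-hexadecylfuran-2-yl)acetate F2. Sensitised photooxygenation of F2 (O2, tetraphenylporphyrin, hν, CH2Cl2, −78 °C) should give the furan endoperoxide methyl 2-(4-hexadecyl-2,3,7-trioxabicyclo[2.2.1]hept-5-en-1-yl)acetate F3. F3 is reduced in the same flask with dimethyl sulfide to enedione 11, so no acid is used and step 5 is bypassed.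

Step 6. Uncatalysed closure, or retro-aldol opening and re-closure of the product, may compete with the catalyst-bound pathway and erode facial selectivity. The amine may also isomerise the Z-alkene to the E-alkene, which cannot close. The fallback gives up catalyst control for resolution; it sets out from 11 and comes back at 12. Enedione 11 is closed by the known base-mediated aldol (cat. Et3N, CH2Cl2, 0 °C), which should give 12 together with its mirror image methyl (1S,2S)-2-hexadecyl-2-hydroxy-5-oxocyclopent-3-ene-1-carboxylate F4 as the racemate. The two are separated by preparative HPLC on an amylose tris(3,5-dimethylphenylcarbamate) stationary phase, and the (1R,2R) fraction is taken as 12.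

Step 3. With the furan as the limiting partner, further alkylation at C3/C4 and oxidative degradation of the ring by hydroxyl radicals may compete. The fallback replaces the radical substitution by a polar sequence; it sets out from 5 and comes back at 7. Friedel–Crafts hydroxyalkylation of C5 with methyl glyoxylate (cat. Yb(OTf)3, CH2Cl2, rt) should give 5-[5-(1-hydroxy-2-methoxy-2-oxoethyl)furan-2-yl]pentanoic acid F5. Acetylation (Ac2O, pyridine, cat. DMAP; aqueous work-up) gives 5-[5-(1-acetoxy-2-methoxy-2-oxoethyl)furan-2-yl]pentanoic acid F6. Reductive removal of the α-acetoxy group with samarium diiodide (THF–HMPA, MeOH, rt) should then give 7.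

**Further compounds**
F1 | step 4 | 1,3-dioxoisoindolin-2-yl 5-[5-(2-methoxy-2-oxoethyl)furan-2-yl]pentanoate | COC(=O)Cc1ccc(CCCCC(=O)ON2C(=O)c3ccccc3C2=O)o1
F2 | step 4 | methyl 2-(5-hexadecylfuran-2-yl)acetate | CCCCCCCCCCCCCCCCc1ccc(CC(=O)OC)o1
F3 | step 4 | methyl 2-(4-hexadecyl-2,3,7-trioxabicyclo[2.2.1]hept-5-en-1-yl)acetate | CCCCCCCCCCCCCCCCC12C=CC(CC(=O)OC)(OO1)O2
F4 | step 6 | methyl (1S,2S)-2-hexadecyl-2-hydroxy-5-oxocyclopent-3-ene-1-carboxylate | CCCCCCCCCCCCCCCC[C@]1(O)C=CC(=O)[C@H]1C(=O)OC
F5 | step 3 | 5-[5-(1-hydroxy-2-methoxy-2-oxoethyl)furan-2-yl]pentanoic acid (racemic) | COC(=O)C(O)c1ccc(CCCCC(=O)O)o1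
F6 | step 3 | 5-[5-(1-acetoxy-2-methoxy-2-oxoethyl)furan-2-yl]pentanoic acid (racemic) | COC(=O)C(OC(C)=O)c1ccc(CCCCC(=O)O)o1
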